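**Plan**
Retrosynthesis: the pyran ether bond O1–C2 is cut first, opening the flavan to a 1,3-diarylpropan-1-ol. Next comes the C2–C3 bond (B-ring aldehyde plus A-ring 2-arylethyl Grignard reagent), then the two aryl–prenyl bonds at C2' and C3' (Stille) and the aryl–C(CH3)2 bond at C6 (aromatic Claisen).
Forward: the B ring is built from 5-bromovanillin (steps 1–4) and the A ring from 2,4-dihydroxybenzaldehyde (steps 5–11). The chain is joined in step 12, the silyl ethers are removed in step 13, and the pyran ring, the only ring made, closes in step 14.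
Enabling feature: the 4'-OH of ring B is para to C1', so the carbinol carbon (later C2) can become the exocyclic carbon of a p-quinone methide. The ring-A oxygen on C8a can reach it through a six-membered transition state.
Stereochemistry: C2 is the only stereocentre. The carbinol is carried racemic because ionisation to the planar quinone methide erases it, and the 2S configuration is set by a chiral phosphoric acid during ring closure.

Key step: step 14

Assumption: (R)-TRIP is taken to deliver the 2S flavan. The sense of induction is not established for this substrate, and (S)-TRIP would be used under the same conditions if the opposite sense is found.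
Abbreviation: Ar = 4-(tert-butyldimethylsilyloxy)-5-(2-methylbut-3-en-2-yl)-2-(triisopropylsilyloxy)phenyl.

**Route**

Step 1
Reactants: 1 5-bromovanillin (3-bromo-4-hydroxy-5-methoxybenzaldehyde)
Product: 2 5,6-dibromovanillin (2,3-dibromo-4-hydroxy-5-methoxybenzaldehyde)
Conditions: Br2 (1.1 equiv), Fe powder (cat.), AcOH, rt → 50 °C
Reagents that add atoms: bromine, BrBr
Why: Electrophilic aromatic bromination should go to C6, which is para to the methoxy group, while the other open site (C2) is squeezed between CHO and OMe.

Step 2
Reactants: 2 5,6-dibromovanillin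
Product: 3 2,3-dibromo-4,5-dihydroxybenzaldehyde
Conditions: BBr3, CH2Cl2, −78 °C → rt; then H2O
Reagents that add atoms: none
Why: Lewis-acid cleavage of the aryl methyl ether (BBr3 demethylation) is assisted by the neighbouring phenol through a cyclic borate and leaves the aldehyde and aryl bromides untouched.

Step 3
Reactants: 3 2,3-dibromo-4,5-dihydroxybenzaldehyde
Product: 4 2,3-dibromo-4,5-bis(tert-butyldimethylsilyloxy)benzaldehyde
Conditions: TBSCl (2.5 equiv), imidazole, DMF, rt
Reagents that add atoms: tert-butyldimethylsilyl chloride, CC(C)(C)[Si](C)(C)Cl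
Why: Standard imidazole-mediated silylation of both phenols gives ethers that tolerate the later organometallic steps and leave with fluoride at the end.

Step 4
Reactants: 4 2,3-dibromo-4,5-bis(tert-butyldimethylsilyloxy)benzaldehyde; 5 tributyl(3-methylbut-2-en-1-yl)stannane
Product: 6 4,5-bis(tert-butyldimethylsilyloxy)-2,3-bis(3-methylbut-2-en-1-yl)benzaldehyde
Conditions: 5 (3 equiv), Pd(PPh3)4 (10 mol %), toluene, 110 °C, Ar
Reagents that add atoms: 5 tributyl(3-methylbut-2-en-1-yl)stannane, CCCC[Sn](CCCC)(CCCC)CC=C(C)C
Why: A twofold Stille cross-coupling under neutral, fluoride-free conditions tolerates the aldehyde and aryl silyl ethers, and reductive elimination from the allyl–palladium intermediate at its less substituted terminus should give the linear prenyl groups.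

Step 5
Reactants: 7 2,4-dihydroxybenzaldehyde; 8 prenyl bromide (1-bromo-3-methylbut-2-ene)
Product: 9 2-hydroxy-4-(3-methylbut-2-en-1-yloxy)benzaldehyde
Conditions: 8 (1.1 equiv), KHCO3, MeCN, 60 °C
Reagents that add atoms: 8 prenyl bromide, CC(C)=CCBr
Why: Williamson etherification is selective for the 4-OH because the 2-OH is tied up in a hydrogen bond to the formyl group and is not deprotonated by the weak base.

Step 6
Reactants: 9 2-hydroxy-4-(3-methylbut-2-en-1-yloxy)benzaldehyde
Product: 10 4-(3-methylbut-2-en-1-yloxy)-2-(triisopropylsilyloxy)benzaldehyde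
Conditions: TIPSCl, imidazole, DMAP (cat.), DMF, rt → 40 °C
Reagents that add atoms: triisopropylsilyl chloride, CC(C)[Si](Cl)(C(C)C)C(C)C
Why: Silylation of the remaining phenol breaks the chelate that would steer the coming rearrangement to C3, and the bulky TIPS ether shields C3 and should survive both the heating in step 7 and the aqueous acid in step 10.

Step 7
Reactants: 10 4-(3-methylbut-2-en-1-yloxy)-2-(triisopropylsilyloxy)benzaldehyde
Product: 11 4-hydroxy-5-(2-methylbut-3-en-2-yl)-2-(triisopropylsilyloxy)benzaldehyde
Conditions: PhNEt2, 190 °C, Ar, sealed tube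
Reagents that add atoms: none
Why: The aromatic Claisen ([3,3]-sigmatropic) rearrangement of the aryl prenyl ether delivers the allyl group through its tertiary end to C5, the ortho position that is not flanked by two oxygen substituents and lies para to the donating 2-silyloxy group.

Step 8
Reactants: 11 4-hydroxy-5-(2-methylbut-3-en-2-yl)-2-(triisopropylsilyloxy)benzaldehyde
Product: 12 4-(tert-butyldimethylsilyloxy)-5-(2-methylbut-3-en-2-yl)-2-(triisopropylsilyloxy)benzaldehyde (ArCHO)
Conditions: TBSOTf, 2,6-lutidine, CH2Cl2, 0 °C → rt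
Reagents that add atoms: tert-butyldimethylsilyl triflate, CC(C)(C)[Si](C)(C)OS(=O)(=O)C(F)(F)F
Why: The reactive silyl triflate should silylate the phenol despite the tert-alkyl group next to it, and the non-enolisable aldehyde is inert to it.

Step 9
Reactants: 12 ArCHO
Product: 13 1-Ar-2-methoxyethene (ArCH=CHOMe, E/Z mixture)
Conditions: Ph3P(CH2OMe)Cl, KHMDS, THF, −78 → 0 °C
Reagents that add atoms: (methoxymethyl)triphenylphosphonium chloride, COC[P+](c1ccccc1)(c1ccccc1)c1ccccc1.[Cl-]
Why: Wittig olefination with the methoxymethylene ylide adds the one carbon needed for the chain, and the non-nucleophilic amide base leaves the aryl silyl ethers intact.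

Step 10
Reactants: 13 1-Ar-2-methoxyethene
Product: 15 2-Ar-ethanol (ArCH2CH2OH), via arylacetaldehyde 14 (not isolated)
Conditions: 2 M aq HCl, THF, rt; then NaBH4, MeOH, 0 °C
Reagents that add atoms: water, O
Why: Acid hydrolysis of the enol ether gives the arylacetaldehyde, which is prone to aldol reaction and is therefore reduced at once with borohydride (carbonyl reduction); the 2-O-TIPS group should hold, which prevents benzofuran formation.

Step 11
Reactants: 15 2-Ar-ethanol
Product: 16 2-Ar-ethyl bromide (ArCH2CH2Br)
Conditions: CBr4, PPh3, CH2Cl2, 0 °C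
Reagents that add atoms: carbon tetrabromide, BrC(Br)(Br)Br
Why: The Appel reaction converts the primary alcohol into the bromide under neutral conditions without carbocations, so the vinyl group and silyl ethers are not touched.

Step 12
Reactants: 16 2-Ar-ethyl bromide; 6 4,5-bis(tert-butyldimethylsilyloxy)-2,3-bis(3-methylbut-2-en-1-yl)benzaldehyde
Product: 18 rac-1-[4,5-bis(tert-butyldimethylsilyloxy)-2,3-bis(3-methylbut-2-en-1-yl)phenyl]-3-Ar-propan-1-ol, via arylethylmagnesium bromide 17 (not isolated)
Conditions: 16 (1.3 equiv), Mg turnings, I2 (cat.), THF, 40 °C; then 6, THF, −78 → 0 °C; H2O quench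
Reagents that add atoms: none
Why: Grignard formation and 1,2-addition to the non-enolisable aldehyde forms the C2–C3 bond; the carbinol is racemic, which is harmless because its configuration is erased in step 14.

Step 13
Reactants: 18 tetrasilyl diarylpropanol
Product: 19 rac-4-{3-[4,5-dihydroxy-2,3-bis(3-methylbut-2-en-1-yl)phenyl]-3-hydroxypropyl}-6-(2-methylbut-3-en-2-yl)benzene-1,3-diol
Conditions: TBAF (5 equiv), AcOH (5 equiv), degassed THF, 0 °C; pH 5 aqueous wash to remove ammonium salts; used promptly without silica chromatography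
Reagents that add atoms: none
Why: Fluoride-mediated cleavage of all four aryl silyl ethers is driven by Si–F bond formation, and the acetic acid buffer keeps the phenols protonated so that no base-induced quinone methide formation or catechol autoxidation sets in.

Step 14
Reactants: 19 racemic pentol
Product: 21 Kazinol E, via p-quinone methide 20 (not isolated)
Conditions: (R)-TRIP (10 mol %), CH2Cl2/toluene 1:1 (0.01 M), −20 °C, Ar; filtered through a short NaHCO3/silica pad at full conversion
Reagents that add atoms: none
Why: The phosphoric acid hydrogen-bonds to and protonates the benzylic hydroxyl of 19, and loss of water, pushed by the para 4'-OH, gives the planar p-quinone methide 20, so both enantiomers of the carbinol converge on one intermediate. The chiral phosphate then bridges the quinone methide oxygen (P–OH donor) and the ring-A hydroxyl ortho to the chain (P=O acceptor) and guides that oxygen onto the exocyclic carbon, an oxa-1,6-conjugate addition that forms O1–C2 and restores the catechol. The closest known reaction type is the chiral phosphoric acid-catalysed asymmetric 1,6-addition of nucleophiles to p-quinone methides generated in situ from p-hydroxybenzyl alcohols. The pyran ring closes in the 6-exo-trig mode, the exocyclic C=C of 20 lying outside the new ring. The new stereocentre C2 is set under catalyst control, the 2,4,6-triisopropylphenyl walls of the catalyst exposing one face of the E-configured quinone methide to the tethered phenol. The step needs O- over C-alkylation and must avoid attack by the 2'-prenyl olefin, intermolecular arylation and reopening of the product: only the ortho hydroxyl can reach C2 through a six-membered transition state, the arene carbon within reach is meta to both ring-A oxygens, high dilution disfavours intermolecular attack at the carbon between the two ring-A hydroxyls, and the weak acid at low temperature should leave the prenyl groups and the formed benzylic ether untouched.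

**Compound list**
1 | 5-bromovanillin (3-bromo-4-hydroxy-5-methoxybenzaldehyde) | COc1cc(C=O)cc(Br)c1O | starting material
2 | 5,6-dibromovanillin (2,3-dibromo-4-hydroxy-5-methoxybenzaldehyde) | COc1cc(C=O)c(Br)c(Br)c1O | intermediate
3 | 2,3-dibromo-4,5-dihydroxybenzaldehyde | O=Cc1cc(O)c(O)c(Br)c1Br | intermediate
4 | 2,3-dibromo-4,5-bis(tert-butyldimethylsilyloxy)benzaldehyde | O=Cc1cc(O[Si](C)(C)C(C)(C)C)c(O[Si](C)(C)C(C)(C)C)c(Br)c1Br | intermediate
5 | tributyl(3-methylbut-2-en-1-yl)stannane | CCCC[Sn](CCCC)(CCCC)CC=C(C)C | starting material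
6 | 4,5-bis(tert-butyldimethylsilyloxy)-2,3-bis(3-methylbut-2-en-1-yl)benzaldehyde | O=Cc1cc(O[Si](C)(C)C(C)(C)C)c(O[Si](C)(C)C(C)(C)C)c(CC=C(C)C)c1CC=C(C)C | intermediate
7 | 2,4-dihydroxybenzaldehyde | O=Cc1ccc(O)cc1O | starting material
8 | prenyl bromide (1-bromo-3-methylbut-2-ene) | CC(C)=CCBr | starting material
9 | 2-hydroxy-4-(3-methylbut-2-en-1-yloxy)benzaldehyde | O=Cc1ccc(OCC=C(C)C)cc1O | intermediate
10 | 4-(3-methylbut-2-en-1-yloxy)-2-(triisopropylsilyloxy)benzaldehyde | O=Cc1ccc(OCC=C(C)C)cc1O[Si](C(C)C)(C(C)C)C(C)C | intermediate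
11 | 4-hydroxy-5-(2-methylbut-3-en-2-yl)-2-(triisopropylsilyloxy)benzaldehyde | O=Cc1cc(C(C)(C)C=C)c(O)cc1O[Si](C(C)C)(C(C)C)C(C)C | intermediate
12 | 4-(tert-butyldimethylsilyloxy)-5-(2-methylbut-3-en-2-yl)-2-(triisopropylsilyloxy)benzaldehyde | O=Cc1cc(C(C)(C)C=C)c(O[Si](C)(C)C(C)(C)C)cc1O[Si](C(C)C)(C(C)C)C(C)C | intermediate
13 | 1-Ar-2-methoxyethene (E/Z mixture) | COC=Cc1cc(C(C)(C)C=C)c(O[Si](C)(C)C(C)(C)C)cc1O[Si](C(C)C)(C(C)C)C(C)C | intermediate
14 | 2-Ar-acetaldehyde | O=CCc1cc(C(C)(C)C=C)c(O[Si](C)(C)C(C)(C)C)cc1O[Si](C(C)C)(C(C)C)C(C)C | intermediate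
15 | 2-Ar-ethanol | OCCc1cc(C(C)(C)C=C)c(O[Si](C)(C)C(C)(C)C)cc1O[Si](C(C)C)(C(C)C)C(C)C | intermediate
16 | 2-Ar-ethyl bromide | BrCCc1cc(C(C)(C)C=C)c(O[Si](C)(C)C(C)(C)C)cc1O[Si](C(C)C)(C(C)C)C(C)C | intermediate
17 | 2-Ar-ethylmagnesium bromide | Br[Mg]CCc1cc(C(C)(C)C=C)c(O[Si](C)(C)C(C)(C)C)cc1O[Si](C(C)C)(C(C)C)C(C)C | intermediate
18 | rac-1-[4,5-bis(tert-butyldimethylsilyloxy)-2,3-bis(3-methylbut-2-en-1-yl)phenyl]-3-Ar-propan-1-ol | C=CC(C)(C)c1cc(CCC(O)c2cc(O[Si](C)(C)C(C)(C)C)c(O[Si](C)(C)C(C)(C)C)c(CC=C(C)C)c2CC=C(C)C)c(O[Si](C(C)C)(C(C)C)C(C)C)cc1O[Si](C)(C)C(C)(C)C | intermediate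
19 | rac-4-{3-[4,5-dihydroxy-2,3-bis(3-methylbut-2-en-1-yl)phenyl]-3-hydroxypropyl}-6-(2-methylbut-3-en-2-yl)benzene-1,3-diol | C=CC(C)(C)c1cc(CCC(O)c2cc(O)c(O)c(CC=C(C)C)c2CC=C(C)C)c(O)cc1O | intermediate
20 | (E)-p-quinone methide: 4-{3-[2,4-dihydroxy-5-(2-methylbut-3-en-2-yl)phenyl]propylidene}-6-hydroxy-2,3-bis(3-methylbut-2-en-1-yl)cyclohexa-2,5-dien-1-one | C=CC(C)(C)c1cc(CC/C=C2\C=C(O)C(=O)C(CC=C(C)C)=C2CC=C(C)C)c(O)cc1O | intermediate
21 | Kazinol E, 5-[(2S)-7-hydroxy-6-(2-methylbut-3-en-2-yl)-3,4-dihydro-2H-chromen-2-yl]-3,4-bis(3-methylbut-2-en-1-yl)benzene-1,2-diol | C=CC(C)(C)c1cc2c(cc1O)O[C@H](c1cc(O)c(O)c(CC=C(C)C)c1CC=C(C)C)CC2 | target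

**Count and risks**
Total step count: 14. Longest linear sequence: 10 steps (steps 5–14, from 2,4-dihydroxybenzaldehyde). The B-ring branch (steps 1–4) joins at step 12.

Steps most likely to fail:

Step 14. What may go wrong is weak facial discrimination when the phenol adds to the quinone methide, or loss of enantiopurity because the benzylic aryl ether reopens under the acid. The fallback sets out from 19: ring closure with an achiral Brønsted acid (diphenyl phosphate, 5 mol %, CH2Cl2, 0 °C) through the same quinone methide should give racemic Kazinol E F1. Preparative HPLC on a polysaccharide chiral stationary phase then separates the enantiomers, and the route is rejoined at 21. The 2R enantiomer can be returned to F1 by brief treatment with the same acid and resolved again.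

Step 4. What may go wrong is stalling after the first prenyl transfer, because oxidative addition into the second C–Br bond, wedged between a prenyl group and a silyloxy group, is slow; part of the allyl group may also be transferred through its tertiary end. The fallback sets out from 4: the aldehyde is masked as 2,3-dibromo-4,5-bis(tert-butyldimethylsilyloxy)benzaldehyde dimethyl acetal F2 (HC(OMe)3, PPTS, MeOH). A linear-selective Negishi coupling with prenylzinc bromide (from 8, Zn dust, LiCl, THF) under a Pd/CPhos catalyst should then install both prenyl groups to give 4,5-bis(tert-butyldimethylsilyloxy)-2,3-bis(3-methylbut-2-en-1-yl)benzaldehyde dimethyl acetal F3. PPTS in wet acetone frees the aldehyde, and the route is rejoined at 6.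

Step 7. What may go wrong is thermal loss of the prenyl group as isoprene, or further reaction of the freshly formed ortho-(1,1-dimethylallyl)phenol (abnormal Claisen rearrangement, ring closure onto the vinyl group) during prolonged heating. The fallback sets out from 10: the rearrangement is run as an acylative Claisen in PhNEt2 with acetic anhydride and sodium acetate, so that the phenol is captured at once as 4-acetoxy-5-(2-methylbut-3-en-2-yl)-2-(triisopropylsilyloxy)benzaldehyde F4. Catalytic K2CO3 in methanol at 0 °C then removes the activated acetate (para to the formyl group), and the route is rejoined at 11.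

Further compounds
F1 | step 14 | racemic Kazinol E | C=CC(C)(C)c1cc2c(cc1O)OC(c1cc(O)c(O)c(CC=C(C)C)c1CC=C(C)C)CC2
F2 | step 4 | 2,3-dibromo-4,5-bis(tert-butyldimethylsilyloxy)benzaldehyde dimethyl acetal | COC(OC)c1cc(O[Si](C)(C)C(C)(C)C)c(O[Si](C)(C)C(C)(C)C)c(Br)c1Br
F3 | step 4 | 4,5-bis(tert-butyldimethylsilyloxy)-2,3-bis(3-methylbut-2-en-1-yl)benzaldehyde dimethyl acetal | COC(OC)c1cc(O[Si](C)(C)C(C)(C)C)c(O[Si](C)(C)C(C)(C)C)c(CC=C(C)C)c1CC=C(C)C
F4 | step 7 | 4-acetoxy-5-(2-methylbut-3-en-2-yl)-2-(triisopropylsilyloxy)benzaldehyde | CC(=O)Oc1cc(O[Si](C(C)C)(C(C)C)C(C)C)c(C=O)cc1C(C)(C)C=C
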